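Birch and ash, charged at 0.56 M and 0.88 M, were what I had for a flask at 0.40 M.

| flask | starting material | remark | time |
|---|---|---|---|
| birch | 0.56 M | run made earlier |  |
| ash | 0.88 M | run made earlier |  |
| flask | 0.40 M |  | 40 min |

| run | time / min | target / % | starting material / % |
|---|---|---|---|
| birch | 1.50 | 11.9 | 62.4 |
| birch | 2.50 | 22.2 | 45.3 |
| birch | 5.00 | 34.2 | 19.9 |
| birch | 8.00 | 33.0 | 7.3 |
| birch | 15.0 | 17.8 | 0.9 |
| birch | 25.0 | 6.1 | 0.2 |
| birch | 40.0 | 1.3 | 0 |
| ash | 1.50 | 11.7 | 62.1 |
| ash | 2.50 | 21.7 | 44.6 |
| ash | 5.00 | 34.2 | 19.4 |
| ash | 8.00 | 32.7 | 6.8 |
| ash | 15.0 | 17.2 | 1.0 |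
| ash | 25.0 | 5.6 | 0 |
| ash | 40.0 | 0.8 | 0 |

(scatter of a reading: 0.3 percentage points)

1. time up to 40 min at which target stands highest
2. the amount of target, in percent of the starting material charged, at that time
3. earliest time at which at least nineteen twentieths of that best amount are there, in min
4. latest time at which they still are, in min



Target rose in both runs, then sank by 40.0 min to 1.3% in birch and 0.8% in ash, so the end state held little target and the highest point lay inside the run. The two highest birch readings were 34.2% at 5.00 min and 33.0% at 8.00 min. I read the peak between them, a little before the midpoint, 6.50 min, since the earlier reading stood higher.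

Then I turned the question round: what would a thinner charge need to show for its curve to stand apart? At 8.00 min the birch reading lay 0.3 percentage points above the ash reading, a gap about the size of the scatter of one reading, so what follows is a loose reading. That gap per molar of charge is the charge slope s, 0.00938 L mol⁻¹, a fraction of the charge. Going down from birch to the flask, s gave a shift of 0.15 points, less than the scatter of 0.3 points. To reach that scatter the gap needed 0.6 points, twice what stood. So I took the birch curve for the flask.

The forecast gave 6.2 min, 35.3% and a window from 4.6 min to 7.9 min, saying of the decay of starting material that “concentration hardly matters”.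

The flask peaked at 6.07 min with 35.7%, inside a window from 4.61 min to 7.90 min.

    intermediate ⇌ target (K = 9.00, k = 0.0112 s⁻¹)
    intermediate ⇌ isomer of the product (K = 98.2, k = 0.00408 s⁻¹)
    starting material → intermediate (k = 0.00527 s⁻¹)
    target → over-reaction product (k = 0.00190 s⁻¹)
    starting material + target → side product (k = 8.39 × 10⁻⁴ L mol⁻¹ s⁻¹)

At 4.00 min the flask still held 27.9% starting material and 15.5% intermediate while target climbed. By 20.0 min the flask's starting material stood at 0.164%, and target, down to 10.3%, had gone on into over-reaction product, now 51.9%. For the neighbour charged at 0.68 M, s, read at 8.00 min and laid on the peak as an estimate, takes 0.26 points off the flask's best, giving 35.4%. The computed best there is 35.1%.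

The readings are simulated on assumed constants; scatter was added.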